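The pitfall in these runs is to carry a ratio read late back to an early hour: no two readings of a series differ by more than 1.6 percentage points, and even the earliest reading, at 1.25 d, stands far later than the asked 15 min. Z is turned into E and Q in the presence of the catalyst X and the solid G.

| flask | Z | G | X | remark | time |
|---|---|---|---|---|---|
| north-west | 0.80 M | 0.72 M | 1.1 mM | run made earlier |  |
| south | 0.80 M | 0.72 M | 2.4 mM | run made earlier |  |
| south-east | 0.40 M | 0.72 M | 1.6 mM | run made earlier |  |
| flask | 0.80 M | 0.720 M | 1.6 mM |  | 15 d |

| run | time / d | Q / % | E / % |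
|---|---|---|---|
| north-west | 3.00 | 41.4 | 48.1 |
| north-west | 6.00 | 41.7 | 47.7 |
| north-west | 10.0 | 41.3 | 48.2 |
| north-west | 12.0 | 41.8 | 48.4 |
| north-west | 15.0 | 42.1 | 47.5 |
| south | 1.25 | 25.1 | 63.7 |
| south | 4.00 | 24.8 | 64.0 |
| south | 8.00 | 25.2 | 64.2 |
| south | 10.0 | 26.2 | 64.1 |
| south | 15.0 | 26.4 | 63.9 |
| south-east | 1.25 | 42.1 | 58.4 |
| south-east | 4.00 | 42.6 | 57.2 |
| south-east | 8.00 | 42.9 | 56.8 |
| south-east | 10.0 | 42.7 | 57.8 |
| south-east | 15.0 | 41.8 | 57.7 |

(scatter of a reading: 0.5 percentage points)

1. ratio of Q to E at 15 min
2. ratio of Q to E at 8.0 h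
3. ratio of Q to E at 15 d
4. which of Q and E there is more of at 15 d

- solid, in amounts per volume of the solution: G
- at the start none of G is in solution

One thing looks contradictory. The south-east run has the flask's own charge of X, 1.6 mM, and reads a [Q]/[E] of 0.737, yet the other two runs point elsewhere. To see this, take the even split as the zero of the scale and define the level charge as [X] times the late [Q]/[E], the charge at which a ratio falling inversely with X puts Q and E level. The north-west run, with a ratio of 0.868, gives 0.955 mM. The south run, with twice the X and a ratio of 0.399, gives 0.958 mM. The south-east run gives 1.18 mM, which is higher.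

The totals clear this up. In the north-west run Q and E reach 89.6% of the Z charged, and G was charged at 90.0% of Z, so G is the limiting reagent there. In the south-east run they reach 99.5%, with G at 180% of Z. The flask has the G to Z proportion of the north-west and south runs, 90.0%, which is lower than the south-east run's, so my reckoning gives it the mean of those two runs' values, a level charge of 0.957 mM. My reckoning gives a late ratio of 0.598, with E ahead because the flask's X stands above the level charge.

The forecast gave 0.5 at 15 min, 0.53 at 8.0 h and 0.594 at 15 d, the last differing slightly from my 0.598, with E leading, and it warned: “The early value is uncertain because G dissolves gradually and no early data exist.”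

The flask gives 7.70 at 15 min, 0.820 at 8.0 h and 0.605 at 15 d, with E leading. The forecast's early value lies lower by a factor of 15.4. Q and E stand level at 0.231 d, at 29.5% of the Z charged each, and the late ratio of the flask returns a level charge of 0.968 mM, against the 0.957 mM reckoned from the runs.

    L + J → X + E (k = 470 M⁻¹ h⁻¹)
    X + D ⇌ J (K = 33.0 M⁻¹, k = 390 M⁻¹ h⁻¹)
    G ⇌ L, rate k3*(cs3 - [L]) while solid is left; crystals form when [L] > cs3 (solubility = 0.560 M, k = 10.0 h⁻¹)
    Z + X → X + D (k = 91.0 M⁻¹ h⁻¹)
    Z + L → Q (k = 0.210 M⁻¹ h⁻¹)

The neighbour with 1.2 M of G, 1.50 equiv to Z at the same X, is reckoned the same way. Its [Q]/[E] of 0.835 at 15 d gives a level charge of 1.34 mM, higher than the flask's 0.968 mM and, like the south-east run's 1.18 mM, on the G-rich side. Its ratio at 15 min is the flask's, 7.70, and at 8.0 h it reads 0.976. At the end, of the Z charged, it holds E 54.5%, Q 45.5% and D 0%, against D 9.86% in the flask, and 0.400 M of L stands over.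

(The runs were computed for substances that don't exist.)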